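I kept my books in one unit, the substrate charge, so that every amount below is a share of it.

| flask | substrate | partner | remark | time |
|---|---|---|---|---|
| alder | 0.10 M | 0.095 M | run made earlier |  |
| ash | 0.067 M | 0.095 M | run made earlier |  |
| elm | 0.15 M | 0.095 M | run made earlier |  |
| birch | 0.10 M | 0.14 M | run made earlier |  |
| zeta | 0.10 M | 0.0950 M | a closed flask charged with all of it at once and left for 8.0 h | 8.0 h |
| eta | 0.10 M (fed, over 6.40 h) | 0.0950 M | a stirred flask in which substrate is dosed at a steady rate over 6.40 h without added volume, worked up at 8.0 h | 8.0 h |
| epsilon | 0.10 M | 0.0950 M | a single well-mixed tank run continuously and read at steady state, 8.0 h in it on average |  |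
| alpha | 0.10 M | 0.0950 M (fed, over 6.40 h) | a stirred flask in which partner is dosed at a steady rate over 6.40 h without added volume, worked up at 8.0 h | 8.0 h |

| run | time / h | intermediate / % | target / % | substrate / % |
|---|---|---|---|---|
| alder | 0.667 | 66 | 31 | 1 |
| alder | 1.00 | 55 | 46 | 2 |
| alder | 2.00 | 43 | 56 | 1 |
| alder | 3.00 | 32 | 64 | 2 |
| alder | 5.00 | 26 | 68 | 1 |
| alder | 8.00 | 22 | 69 | 0 |
| ash | 0.833 | 60 | 39 | 3 |
| ash | 1.50 | 37 | 56 | 1 |
| ash | 2.50 | 28 | 66 | 0 |
| ash | 3.00 | 21 | 68 | 0 |
| ash | 4.00 | 14 | 74 | 0 |
| ash | 5.00 | 15 | 70 | 0 |
| elm | 0.833 | 66 | 33 | 1 |
| elm | 1.50 | 54 | 46 | 0 |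
| elm | 2.50 | 45 | 50 | 0 |
| elm | 3.00 | 45 | 48 | 0 |
| elm | 4.00 | 42 | 54 | 0 |
| elm | 5.00 | 40 | 54 | 2 |
| birch | 0.417 | 67 | 29 | 4 |
| birch | 1.33 | 32 | 59 | 0 |
| birch | 2.00 | 23 | 69 | 0 |
| birch | 3.00 | 16 | 71 | 0 |
| birch | 5.00 | 10 | 75 | 0 |

(readings scatter by 1.5 percentage points)

- the stated concentrations are those of everything mixed, before any reaction; amounts are the same in each set-up
- the feed brings no volume worth counting
- the earlier runs were made in a closed, stirred flask

- the set-up with the highest amount of intermediate at the outlet or at the end, in percent of the substrate put in ("none" if the first two lie within 2 percentage points) (zeta / eta / epsilon / alpha / none)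
- amount of intermediate at the outlet or at the end, in percent of the substrate put in, zeta
- amount of intermediate at the outlet or at the end, in percent of the substrate put in, eta
- amount of intermediate at the outlet or at the end, in percent of the substrate put in, epsilon
- amount of intermediate at the outlet or at the end, in percent of the substrate put in, alpha

Substrate was nearly gone in each run by the last readings, so what was charged had to stand as intermediate, target or a missing part. At 5.00 h the missing part was larger in birch, with its extra partner, than in alder: 15.0% against 6.00%. I therefore took it for over-reaction product, made from target with a further partner, which costs two partners where target costs one.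

Adding up gave a ledger for a flask charged with less partner than substrate, once its substrate is used: intermediate equals the partner shortfall, the part of the substrate charge that the partner charge fails to cover, 5.00% here, plus over-reaction product, plus unspent partner.

For zeta, which has alder's charge, that gave a bracket. Unspent partner cannot fall below nil, and alder's missing part read 9.00% at 8.00 h, so the bound from below was 14.0%. Intermediate fell from reading to reading in alder, so its 5.00 h reading of 26% was my bound from above, and I committed to the 8.00 h reading of 22% inside it. To rank the set-ups the ledger needs the sum of over-reaction product and unspent partner, and I did not reckon that sum by hand for eta, epsilon or alpha, so I committed to no ranking of my own.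

The forecast gave 22%, 30%, 38% and 31% for zeta, eta, epsilon and alpha, with epsilon best, since “its low conversion leaves the most intermediate”, and its zeta figure lay inside my bracket.

    substrate → intermediate (k = 0.00280 s⁻¹)
    partner + intermediate → target (k = 0.00260 M⁻¹ s⁻¹)
    partner + target → over-reaction product (k = 3.60 × 10⁻⁴ M⁻¹ s⁻¹)

The flasks gave 19.8%, 29.6%, 37.3% and 27.2%, with epsilon best. Zeta held 10.5% of over-reaction product and 4.5% of its own partner charge at 8.00 h. The ledger then reads 19.8%, inside the bracket.

Take one more flask, zeta with 0.40 M of substrate, where partner is the limiting reagent. The shortfall there is 76.2%. Computed at 8.00 h, it holds 76.7% of intermediate, with 0.468% of over-reaction product and 0% of partner left.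

The data were computed with constants of no real substance, and the scatter is random.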